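Side-chain atoms: C1' (ArOCH2), C2'/C3' (oxirane, ring C), C4', C5' (CH–O), C6', C7' (CH–CH3), C8' (C=O); the lactone is ring D. Ring D is cut at C7'–C8' and O–C8', exploiting the fact that its C5' oxygen and its C7' methine with a methyl group map onto a C5' carbinol carrying an allyl group: CO enters at the internal alkene carbon and the terminal carbon ends as the methyl. One hydroxyl-tethered rhodium hydroformylation makes C7'–C8', sets C7' and closes the lactol through the same oxygen. The precursor, homoallylic alcohol 13, already holds the coumarin ether and the oxirane; its C5' centre comes from (S)-epichlorohydrin. Lactol oxidation completes the target.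

Key step: step 8

Remark: the target is taken as drawn, (2'R,3'R,5'S,7'R), with the C7' methyl trans to the C5' substituent on ring D; (S)-epichlorohydrin and 7-hydroxy-8-methoxycoumarin are taken as purchasable.

Step 1
Reactants: 1 (S)-epichlorohydrin [(2S)-2-(chloromethyl)oxirane]; 2 vinylmagnesium bromide
Product: 3 (2S)-1-chloropent-4-en-2-ol
Conditions: CuI (10 mol%), THF, −40 → −20 °C; then 1 M HCl, 0 °C
Reagents that add atoms: vinylmagnesium bromide (2), C=C[Mg]Br
Why: Copper-catalysed Grignard opening of the oxirane at its unsubstituted carbon (chloride retained) is standard for epichlorohydrin; no bond to the stereocentre is broken, so the (S) centre, the future C5', is taken over from the chiral pool.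

Step 2
Reactants: 3 (2S)-1-chloropent-4-en-2-ol; 4 lithium acetylide–ethylenediamine complex
Product: 6 (4S)-hept-1-en-6-yn-4-ol, via (2S)-2-allyloxirane 5 (not isolated)
Conditions: 4 (3 equiv), DMSO, 0 °C → rt; then H2O
Reagents that add atoms: lithium acetylide (as its ethylenediamine complex 4), [Li]C#C
Why: The lithium alkoxide closes to the oxirane by intramolecular Williamson displacement of chloride and acetylide then opens it at the CH2 terminus (epoxide alkynylation in DMSO); the C–O bond at the stereocentre stays intact, so C5' remains (S) and the volatile oxirane need not be handled.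

Step 3
Reactants: 6 (4S)-hept-1-en-6-yn-4-ol
Product: 7 tert-butyl{[(4S)-hept-1-en-6-yn-4-yl]oxy}dimethylsilane
Conditions: TBSCl, imidazole, DMF, rt
Reagents that add atoms: tert-butyldimethylsilyl chloride, CC(C)(C)[Si](C)(C)Cl
Why: Standard silylation of a secondary alcohol; the silyl ether keeps the carbinol inert to AlMe3 and out of the later Mitsunobu step and is removable under buffered fluoride.

Step 4
Reactants: 7 tert-butyl{[(4S)-hept-1-en-6-yn-4-yl]oxy}dimethylsilane
Product: 9 (2E,5S)-5-{[tert-butyl(dimethyl)silyl]oxy}-3-methylocta-2,7-dien-1-ol, via E-alkenyldimethylalane 8 (not isolated)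
Conditions: AlMe3 (3 equiv), Cp2ZrCl2 (0.25 equiv), CH2Cl2, 0 °C → rt; then (CH2O)n, 0 °C → rt; aq. potassium sodium tartrate
Reagents that add atoms: trimethylaluminium, C[Al](C)C; formaldehyde (as paraformaldehyde), C=O
Why: Negishi zirconium-catalysed methylalumination adds CH3 and Al syn across the terminal alkyne with CH3 on the internal carbon (the isolated alkene is inert to Cp2ZrCl2/AlMe3), and the alkenyl–Al bond then adds to formaldehyde with retention, which fixes the E geometry (CH2OH cis to CH3).

Step 5
Reactants: 9 (2E,5S)-5-{[tert-butyl(dimethyl)silyl]oxy}-3-methylocta-2,7-dien-1-ol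
Product: 10 {(2R,3R)-3-[(2S)-2-{[tert-butyl(dimethyl)silyl]oxy}pent-4-en-1-yl]-3-methyloxiran-2-yl}methanol
Conditions: Ti(OiPr)4 (10 mol%), D-(−)-diethyl tartrate (12 mol%), t-BuOOH (2 equiv, decane), 4 Å MS, CH2Cl2, −20 °C
Reagents that add atoms: tert-butyl hydroperoxide, CC(C)(C)OO
Why: Sharpless asymmetric epoxidation of an E-trisubstituted allylic alcohol; D-(−)-diethyl tartrate should deliver oxygen to the face that gives the (2R,3R)-oxirane (the mirror-image sense of the L-(+)-tartrate epoxidation of geraniol), reagent control overriding the remote C5' centre, while the terminal alkene, lacking an allylic hydroxyl, is not epoxidised.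

Step 6
Reactants: 10 {(2R,3R)-3-[(2S)-2-{[tert-butyl(dimethyl)silyl]oxy}pent-4-en-1-yl]-3-methyloxiran-2-yl}methanol; 11 7-hydroxy-8-methoxy-2H-chromen-2-one
Product: 12 7-({(2R,3R)-3-[(2S)-2-{[tert-butyl(dimethyl)silyl]oxy}pent-4-en-1-yl]-3-methyloxiran-2-yl}methoxy)-8-methoxy-2H-chromen-2-one
Conditions: PPh3, DIAD, THF, 0 °C → rt
Reagents that add atoms: none
Why: Mitsunobu etherification, in which the acidic 7-OH of the coumarin displaces the primary alkoxyphosphonium at C1' by SN2; no stereocentre is involved and oxiranylmethanols are established partners for phenol Mitsunobu coupling.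

Step 7
Reactants: 12 7-({(2R,3R)-3-[(2S)-2-{[tert-butyl(dimethyl)silyl]oxy}pent-4-en-1-yl]-3-methyloxiran-2-yl}methoxy)-8-methoxy-2H-chromen-2-one
Product: 13 7-({(2R,3R)-3-[(2S)-2-hydroxypent-4-en-1-yl]-3-methyloxiran-2-yl}methoxy)-8-methoxy-2H-chromen-2-one
Conditions: Bu4NF, AcOH (1:1), THF, rt
Reagents that add atoms: none
Why: Fluoride cleavage of the silyl ether; buffering with acetic acid keeps the medium non-basic, so that no alkoxide attacks the oxirane or the coumarin lactone, and it frees the single hydroxyl that the key step needs.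

Step 8
Reactants: 13 7-({(2R,3R)-3-[(2S)-2-hydroxypent-4-en-1-yl]-3-methyloxiran-2-yl}methoxy)-8-methoxy-2H-chromen-2-one
Product: 15 lactol 7-({(2R,3R)-3-{[(2S,4R)-5-hydroxy-4-methyloxolan-2-yl]methyl}-3-methyloxiran-2-yl}methoxy)-8-methoxy-2H-chromen-2-one (both C8' anomers), via hydroxy aldehyde 14 (not isolated)
Conditions: Rh(acac)(CO)2 (2 mol%), scaffolding ligand L* (15 mol%; single enantiomer of the 2-isopropoxy-1-methyl-3-phenyl-2,3-dihydro-1H-1,3-benzazaphosphole type), pTsOH (0.1 mol%), CO/H2 (1:1, 14 bar), benzene, 45 °C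
Reagents that add atoms: carbon monoxide, [C-]#[O+]
Why: Proposed new method: acid-catalysed exchange puts the C5' oxygen of 13 on the N,O-acetal carbon of L* in place of isopropoxide, so the phosphorus-bound rhodium hydride sits next to the alkene; intramolecular hydrometalation places rhodium on C7' and hydride on the terminal carbon (the future methyl), CO insertion forms C7'–C8', and hydrogenolysis releases aldehyde 14 and the ligand. The closest known reaction type is branched hydroformylation of homoallylic alcohols directed by a reversibly bound phosphorus ligand, giving gamma-lactols; the new demand is that C7' be set relative to an existing C5' carbinol centre, for which control is not established. Ring D closes by 5-exo-trig addition of the C5' hydroxyl to the C8' aldehyde, which should outpace enolisation and so preserve C7'. The (R) configuration at C7' (methyl trans to the C5' substituent) requires formyl delivery to the Re face of C7'; this is decided in the tethered chelate, where the C4' chain should lie pseudo-equatorial and the stereogenic phosphorus/acetal unit of the enantiopure ligand selects the face, the matched ligand enantiomer being identified by running both. Branched regioselectivity is secured by the tether from the only free hydroxyl of 13, and chemoselectivity by the near-neutral, mild conditions (the trace sulfonic acid is buffered by the excess ligand, so the oxirane should survive) and by the low reactivity of the conjugated coumarin C3=C4 bond.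

Step 9
Reactants: 15 lactol 7-({(2R,3R)-3-{[(2S,4R)-5-hydroxy-4-methyloxolan-2-yl]methyl}-3-methyloxiran-2-yl}methoxy)-8-methoxy-2H-chromen-2-one
Product: 16 7-({(2R,3R)-3-methyl-3-{[(2S,4R)-4-methyl-5-oxooxolan-2-yl]methyl}oxiran-2-yl}methoxy)-8-methoxy-2H-chromen-2-one (target)
Conditions: TEMPO (0.2 equiv), PhI(OAc)2 (2 equiv), CH2Cl2, rt
Reagents that add atoms: none
Why: Oxoammonium (TEMPO) oxidation with PhI(OAc)2 as terminal oxidant converts lactols to lactones at room temperature under near-neutral conditions, so the C7' centre next to the new carbonyl should not epimerise and the oxirane and coumarin should be untouched.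

Compound list
1 | (S)-epichlorohydrin, (2S)-2-(chloromethyl)oxirane | ClC[C@@H]1CO1 | starting material
2 | vinylmagnesium bromide | C=C[Mg]Br | starting material
3 | (2S)-1-chloropent-4-en-2-ol | ClC[C@@H](O)CC=C | intermediate
4 | lithium acetylide–ethylenediamine complex | [Li]C#C.NCCN | starting material
5 | (2S)-2-(prop-2-en-1-yl)oxirane, (2S)-2-allyloxirane (not isolated) | C=CC[C@H]1CO1 | intermediate
6 | (4S)-hept-1-en-6-yn-4-ol | C#CC[C@@H](O)CC=C | intermediate
7 | tert-butyl{[(4S)-hept-1-en-6-yn-4-yl]oxy}dimethylsilane | C#CC[C@@H](O[Si](C)(C)C(C)(C)C)CC=C | intermediate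
8 | [(1E,4S)-4-{[tert-butyl(dimethyl)silyl]oxy}-2-methylhepta-1,6-dien-1-yl]dimethylalumane (not isolated) | C[Al](C)/C=C(\C)C[C@@H](O[Si](C)(C)C(C)(C)C)CC=C | intermediate
9 | (2E,5S)-5-{[tert-butyl(dimethyl)silyl]oxy}-3-methylocta-2,7-dien-1-ol | OC/C=C(\C)C[C@@H](O[Si](C)(C)C(C)(C)C)CC=C | intermediate
10 | {(2R,3R)-3-[(2S)-2-{[tert-butyl(dimethyl)silyl]oxy}pent-4-en-1-yl]-3-methyloxiran-2-yl}methanol | OC[C@H]1O[C@]1(C)C[C@@H](O[Si](C)(C)C(C)(C)C)CC=C | intermediate
11 | 7-hydroxy-8-methoxy-2H-chromen-2-one | COc1c(O)ccc2ccc(=O)oc12 | starting material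
12 | 7-({(2R,3R)-3-[(2S)-2-{[tert-butyl(dimethyl)silyl]oxy}pent-4-en-1-yl]-3-methyloxiran-2-yl}methoxy)-8-methoxy-2H-chromen-2-one | COc1c(OC[C@H]2O[C@]2(C)C[C@@H](O[Si](C)(C)C(C)(C)C)CC=C)ccc2ccc(=O)oc12 | intermediate
13 | 7-({(2R,3R)-3-[(2S)-2-hydroxypent-4-en-1-yl]-3-methyloxiran-2-yl}methoxy)-8-methoxy-2H-chromen-2-one (key-step precursor) | COc1c(OC[C@H]2O[C@]2(C)C[C@@H](O)CC=C)ccc2ccc(=O)oc12 | intermediate
14 | (2R,4S)-4-hydroxy-5-[(2R,3R)-3-{[(8-methoxy-2-oxo-2H-chromen-7-yl)oxy]methyl}-2-methyloxiran-2-yl]-2-methylpentanal (not isolated) | COc1c(OC[C@H]2O[C@]2(C)C[C@@H](O)C[C@@H](C)C=O)ccc2ccc(=O)oc12 | intermediate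
15 | 7-({(2R,3R)-3-{[(2S,4R)-5-hydroxy-4-methyloxolan-2-yl]methyl}-3-methyloxiran-2-yl}methoxy)-8-methoxy-2H-chromen-2-one (lactol, both anomers) | COc1c(OC[C@H]2O[C@]2(C)C[C@@H]2C[C@@H](C)C(O)O2)ccc2ccc(=O)oc12 | intermediate
16 | 7-({(2R,3R)-3-methyl-3-{[(2S,4R)-4-methyl-5-oxooxolan-2-yl]methyl}oxiran-2-yl}methoxy)-8-methoxy-2H-chromen-2-one | COc1c(OC[C@H]2O[C@]2(C)C[C@@H]2C[C@@H](C)C(=O)O2)ccc2ccc(=O)oc12 | target

Total step count: 9
Longest linear sequence: 9 steps (1 to 16); phenol 11 enters at step 6 as purchased.

Steps most likely to fail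

1. Step 8 (bears the label). What may go wrong: weak or mismatched facial selection at C7' in the tethered chelate; slow exchange of the C5' hydroxyl onto the ligand, so that untethered linear hydroformylation competes; or alkene isomerisation. The fallback uses known chemistry, sets out from 13 and returns at 16. Anti-Markovnikov hydroboration of the terminal alkene (9-BBN, THF; then NaBO3·4H2O) should give the diol 7-({(2R,3R)-3-[(2S)-2,5-dihydroxypentyl]-3-methyloxiran-2-yl}methoxy)-8-methoxy-2H-chromen-2-one F1. TEMPO/PhI(OAc)2 then oxidises the primary alcohol and the lactol that forms to the unsubstituted lactone 7-({(2R,3R)-3-methyl-3-{[(2S)-5-oxooxolan-2-yl]methyl}oxiran-2-yl}methoxy)-8-methoxy-2H-chromen-2-one F2. Kinetic enolisation (LiN(SiMe3)2, THF, −78 °C) and methylation with MeI follow; for enolates of gamma-substituted butyrolactones this alkylation occurs on the face away from the gamma substituent, so it should place the C7' methyl trans and give 16 directly.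

2. Step 4. What may go wrong: incomplete capture of the alkenylalane by formaldehyde (protonolysis to the 1,1-disubstituted alkene on work-up) or eroded regiocontrol of the methylalumination next to the silyl ether. The fallback sets out from 7 and returns at 9. Deprotonation of the alkyne (n-BuLi, THF, −78 °C) and addition to paraformaldehyde should give the propargylic alcohol (5S)-5-{[tert-butyl(dimethyl)silyl]oxy}oct-7-en-2-yn-1-ol F3. Hydroxyl-directed trans-hydroalumination with NaAlH2(OCH2CH2OMe)2 followed by I2 should give (2Z,5S)-5-{[tert-butyl(dimethyl)silyl]oxy}-3-iodoocta-2,7-dien-1-ol F4. Stereoretentive methylation of the alkenyl iodide with Me2CuLi then gives 9 with the same E geometry.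

3. Step 6. What may go wrong: slow substitution at the alkoxyphosphonium stage with competing N-alkylation of the reduced azodicarboxylate, or opening of the oxirane in the activated intermediate. The fallback sets out from 10 and returns at 12. Tosylation (TsCl, Et3N, DMAP, CH2Cl2, 0 °C) should give {(2R,3R)-3-[(2S)-2-{[tert-butyl(dimethyl)silyl]oxy}pent-4-en-1-yl]-3-methyloxiran-2-yl}methyl 4-methylbenzenesulfonate F5. Williamson etherification with phenol 11 (Cs2CO3, DMF, rt) then gives 12 by direct SN2 displacement at the primary C1'.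

Further compounds
F1 | step 8 | 7-({(2R,3R)-3-[(2S)-2,5-dihydroxypentyl]-3-methyloxiran-2-yl}methoxy)-8-methoxy-2H-chromen-2-one | COc1c(OC[C@H]2O[C@]2(C)C[C@@H](O)CCCO)ccc2ccc(=O)oc12
F2 | step 8 | 7-({(2R,3R)-3-methyl-3-{[(2S)-5-oxooxolan-2-yl]methyl}oxiran-2-yl}methoxy)-8-methoxy-2H-chromen-2-one | COc1c(OC[C@H]2O[C@]2(C)C[C@@H]2CCC(=O)O2)ccc2ccc(=O)oc12
F3 | step 4 | (5S)-5-{[tert-butyl(dimethyl)silyl]oxy}oct-7-en-2-yn-1-ol | OCC#CC[C@@H](O[Si](C)(C)C(C)(C)C)CC=C
F4 | step 4 | (2Z,5S)-5-{[tert-butyl(dimethyl)silyl]oxy}-3-iodoocta-2,7-dien-1-ol | OC/C=C(\I)C[C@@H](O[Si](C)(C)C(C)(C)C)CC=C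
F5 | step 6 | {(2R,3R)-3-[(2S)-2-{[tert-butyl(dimethyl)silyl]oxy}pent-4-en-1-yl]-3-methyloxiran-2-yl}methyl 4-methylbenzenesulfonate | Cc1ccc(cc1)S(=O)(=O)OC[C@H]1O[C@]1(C)C[C@@H](O[Si](C)(C)C(C)(C)C)CC=C
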